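The numbers are made up; the result is computed.

How far does this flask get on the reagent it is given, and how much of that ends as target?

starting material 0.18 M; reagent 0.144 M; time 15 d

    starting material + reagent → intermediate A (k1 = 5.1 × 10⁻⁵ /M/s)
    intermediate A ⇌ intermediate B (K2 = 0.77, k2 = 7.2 × 10⁻⁶ /s)
    intermediate A ⇌ intermediate C (K3 = 0.32, k3 = 2.7 × 10⁻⁶ /s)
    reagent + intermediate A → target (k4 = 9.6 × 10⁻⁵ /M/s)

- the reaction counts as stopped when no species that holds the starting material changes by six tenths of a point or more over the second half of the time
- run time (flask): 15 d

1. why nothing more happens at 15 d, or that something still does (the reagent has run out first / all of the starting material has reacted / it is still moving / forward and back rates have come level)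
2. conversion of starting material at 15 d
3. amount of target at 15 d, in percent of the starting material charged
4. amount of intermediate A at 15 d, in percent of the starting material charged
5. amount of intermediate B at 15 d, in percent of the starting material charged

I write the balance of the reagent, the smaller charge. Starting material takes one reagent on becoming intermediate A, and that material takes a second on going on to target, while the exchanges among intermediates A, B and C take none. So, in percent of the starting material charged, conversion plus target equals the reagent consumed. Once the reagent is gone, that sum is the reagent budget, the reagent charge divided by the starting material charge: 80.0%. Two extreme cases show what it allows:

| Converted material ends as | Reagent for each | Conversion | Target |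
|---|---|---|---|
| intermediates A, B and C | one | 80.0% | none |
| target | two | 40.0% | 40.0% |

The first row is the cheap end, and even there 20.0% of the starting material stays unreacted, so the reagent is the limiting reagent. The second row pays two reagents for each, and conversion falls to half of the first row's. Column against column, conversion plus target gives the budget in both rows, and so in any mixture of them: each point of target costs a point of conversion.

With a half-life of 1.1 d for starting material by the first step alone, reagent as charged, short against 15 d, I expect the reagent to run out first. My reckoning stops here, at a sum of 80.0% without a split. The split depends on a race: intermediate A has a half-life of 0.58 d towards target at charged reagent and 1.1 d forward to intermediate B, and the reagent is falling meanwhile.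

The forecast says the reagent has run out first, with conversion 57%, target 23.2%, intermediate A 16.1% and intermediate B 12.4%. Its ground is: “Each target consumes two reagents”. Its conversion and target add to 80.2%.

The flask's answer is that the reagent has run out first, with 0.0094% of the reagent left at 15.0 d, conversion 57.2%, target 22.8%, intermediate A 16.4% and intermediate B 12.6%.

In this flask, conversion and target add to 80.0% against the budget of 80.0%. The neighbouring flask, charged with 0.31 M of starting material, has a budget of 46.5%. So I expect its conversion and target to add to that, with more starting material sharing the same reagent charge. It gives conversion 36.7% and target 9.70%, which add to 46.4%, with 0% of the reagent left.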